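Ring A is numbered C1 (C=CH2), C2, C3, C4 (CHBr), C5 (CMe2), C6 (spiro). Ring B runs C6, C7, C8, C9 (CMeBr), C10 (CHCl), C11. The plan rests on cutting C5–C6, the ring A bond between two fully substituted carbons that flanks the exocyclic alkene at C1. In one operation a bromonium ion, released from an enantioenriched C4-bromo C5-chloride, is opened at C5 by C6 of a tetrasubstituted allylsilane. Ring A closes, the alkene geometry becomes the C6 configuration, and desilylation leaves the methylene. The precursor is an acyclic bromochloride with the C7 arm cis to C2 and the allyl arm cis to CH2SiMe3. Metathesis and epoxide chemistry complete ring B.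

Key step: step 10

Assumption: step 1 uses the antipode of the tridentate salicylaldimine–amino alcohol (Schiff base) ligand that delivers the (R)-bromochloride; both antipodes are equally accessible.

Step 1
Reactants: 1 prenol (3-methylbut-2-en-1-ol)
Product: 2 (2R)-2-bromo-3-chloro-3-methylbutan-1-ol
Conditions: N-bromosuccinimide, ClTi(OiPr)3, chiral Schiff base ligand (10 mol %), hexanes, −20 °C
Reagents that add atoms: N-bromosuccinimide O=C1CCC(=O)N1Br; chlorotitanium triisopropoxide CC(C)O[Ti](Cl)(OC(C)C)OC(C)C
Why: In this catalytic enantioselective bromochlorination of an allylic alcohol, the alkoxide-bound chiral titanium complex hands chloride to the tertiary carbon anti to the bromonium, so the ligand sets the future C4 as R.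

Step 2
Reactants: 2 (2R)-2-bromo-3-chloro-3-methylbutan-1-ol
Product: 3 (2R)-2-bromo-3-chloro-3-methylbutyl trifluoromethanesulfonate
Conditions: Tf2O, 2,6-lutidine, CH2Cl2, −78 °C
Reagents that add atoms: triflic anhydride O=S(=O)(OS(=O)(=O)C(F)(F)F)C(F)(F)F
Why: O-sulfonylation of the primary alcohol with a hindered base at low temperature is faster than any reaction of the two C–halogen bonds, and it does not touch the stereocentre.

Step 3
Reactants: 4 ethyl acetoacetate; 5 4-bromo-2-methylbut-1-ene
Product: 6 ethyl 2-acetyl-5-methylhex-5-enoate
Conditions: NaH, NaI (cat.), THF/DMF, 0 → 60 °C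
Reagents that add atoms: none
Why: This acetoacetic ester alkylation (SN2 of the stabilised enolate on a primary homoallylic halide) installs the C7 arm, and the new stereocentre needs no control because step 5 erases it.

Step 4
Reactants: 6 ethyl 2-acetyl-5-methylhex-5-enoate; 3 (2R)-2-bromo-3-chloro-3-methylbutyl trifluoromethanesulfonate
Product: 8 ethyl (6R)-6-bromo-7-chloro-7-methyl-2-(3-methylbut-3-en-1-yl)-3-oxooctanoate, via sodium lithium dianion 7 (not isolated)
Conditions: NaH, THF, 0 °C; n-BuLi, 0 °C; then 3, −78 °C; AcOH quench
Reagents that add atoms: none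
Why: In this γ-alkylation of a β-keto ester dianion (Weiler alkylation), the terminal carbanion displaces the primary triflate by SN2 and forms C2–C3, and an enolate-type nucleophile has no alkene geometry to lose and is mild enough to spare the hindered secondary bromide and C4.

Step 5
Reactants: 8 ethyl (6R)-6-bromo-7-chloro-7-methyl-2-(3-methylbut-3-en-1-yl)-3-oxooctanoate
Product: 9 ethyl (2Z,6R)-6-bromo-7-chloro-7-methyl-2-(3-methylbut-3-en-1-yl)-3-(trifluoromethylsulfonyloxy)oct-2-enoate
Conditions: Tf2O, Et3N, LiOTf, CH2Cl2, 0 °C
Reagents that add atoms: triflic anhydride O=S(=O)(OS(=O)(=O)C(F)(F)F)C(F)(F)F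
Why: In this chelation-controlled enol triflation the lithium-bridged enolate is sulfonylated on the ketone oxygen, which places OTf cis to the ester (Z) and therefore the C7 arm cis to the C2 chain.

Step 6
Reactants: 9 the (Z)-triflyloxy enoate
Product: 10 (2Z,6R)-6-bromo-7-chloro-1-hydroxy-7-methyl-2-(3-methylbut-3-en-1-yl)oct-2-en-3-yl trifluoromethanesulfonate
Conditions: i-Bu2AlH (2.3 equiv), CH2Cl2, −78 °C; Rochelle salt work-up
Reagents that add atoms: none
Why: 1,2-Reduction of the enoate by the aluminium hydride gives the C11 allylic alcohol, while the vinyl triflate, the alkyl halides and the alkene geometry are inert at this temperature.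

Step 7
Reactants: 10 the (Z)-allylic alcohol
Product: 11 (2Z,6R)-1,6-dibromo-7-chloro-7-methyl-2-(3-methylbut-3-en-1-yl)oct-2-en-3-yl trifluoromethanesulfonate
Conditions: CBr4, PPh3, CH2Cl2, 0 °C
Reagents that add atoms: carbon tetrabromide BrC(Br)(Br)Br
Why: The Appel bromination of a primary allylic alcohol runs under neutral conditions, and the electron-poor triflyloxy alkene disfavours ionisation and allylic transposition.

Step 8
Reactants: 11 the (Z)-allylic bromide; 12 tributyl(vinyl)stannane
Product: 13 (4Z,8R)-8-bromo-9-chloro-9-methyl-4-(3-methylbut-3-en-1-yl)deca-1,4-dien-5-yl trifluoromethanesulfonate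
Conditions: Pd2(dba)3 (2.5 mol %), AsPh3 (10 mol %), THF, 45 °C
Reagents that add atoms: none
Why: In this Stille allyl–vinyl coupling, zerovalent palladium inserts into the allylic C–Br bond much faster than into the hindered vinyl triflate when no chloride is added, and bond formation at the free CH2 terminus gives the allyl arm with the alkene geometry kept.

Step 9
Reactants: 13 the (Z)-dienyl triflate; 14 (trimethylsilyl)methylmagnesium chloride
Product: 15 [(2Z)-2-[(3R)-3-bromo-4-chloro-4-methylpentyl]-6-methyl-3-(prop-2-en-1-yl)hepta-2,6-dien-1-yl]trimethylsilane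
Conditions: Pd(PPh3)4 (5 mol %), THF, 0 °C → rt
Reagents that add atoms: none
Why: The Kumada–Corriu coupling of an enol triflate with a Grignard reagent that has no β-hydrogen is the standard allylsilane synthesis and proceeds with retention, so CH2SiMe3 ends cis to the allyl arm, and silicon comes in last because an allylic leaving group at C11 would otherwise depart with it in a 1,4-elimination.

Step 10
Reactants: 15 the acyclic bromochloride allylsilane
Product: 17 (4R,6S)-4-bromo-5,5-dimethyl-1-methylidene-6-(3-methylbut-3-en-1-yl)-6-(prop-2-en-1-yl)cyclohexane (route numbering), via bromonium chloride ion pair 16 (not isolated)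
Conditions: (CF3)2CHOH (0.01 M), 2,6-di-tert-butyl-4-methylpyridine, 0 °C → rt
Reagents that add atoms: none
Why: In the strongly ionising, weakly nucleophilic solvent the tertiary C5–Cl bond leaves with help from the C4 bromine to give 16, C6 of the allylsilane opens it at C5 from the rear, and the β-silyl cation at C1 gives up Me3Si to chloride, which can only produce the exocyclic methylene. The closest known reactions are the enantiospecific solvolytic bromonium–olefin cyclisation of vicinal bromochlorides and the allylsilane-terminated cation–olefin cyclisation. Ring A closes in a 6-endo mode for both partners (C1 and C6 of the alkene and C4 and C5 of the bromonium all end inside the six-membered ring) through a chair. C6 is the only new stereocentre: rear-side opening forces C4–Br antiperiplanar to the forming C5–C6 bond and hence equatorial, so the retained R centre at C4 chooses the alkene face, and the Z geometry then puts the C7 arm (cis to C2) axial and the allyl arm equatorial, cis to bromine, which is 6S. The step needs reaction at one of four alkenes and desilylation faster than capture of the C1 cation by the C9 alkene or a proton; this is secured because no external electrophilic bromine is present, only the allylsilane (the most nucleophilic π bond) reaches C5 through a six-membered chair, and the hindered pyridine and high dilution remove acid and bimolecular paths.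

Step 11
Reactants: 17 the ring A bromide with two arms
Product: 18 (4R,6S)-4-bromo-5,5,9-trimethyl-1-methylidenespiro[5.5]undec-9-ene (route numbering)
Conditions: second-generation Grubbs catalyst RuCl2(=CHPh)(PCy3)(H2IMes) (5 mol %), CH2Cl2 (0.005 M), 40 °C
Reagents that add atoms: none
Why: Ring-closing metathesis of the monosubstituted and 1,1-disubstituted arms, helped by the geminal substitution at C6, closes ring B as the trisubstituted C9=C10 cyclohexene, while the hindered C1 methylene can form no viable ring and no stereocentre changes.

Step 12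
Reactants: 18 the spiro diene
Product: 19 (4R,6S,9R,10S)-4-bromo-9,10-epoxy-5,5,9-trimethyl-1-methylidenespiro[5.5]undecane (route numbering)
Conditions: mCPBA (1.0 equiv), CH2Cl2, −20 → 0 °C
Reagents that add atoms: 3-chloroperbenzoic acid OOC(=O)c1cccc(Cl)c1
Why: The Prilezhaev epoxidation picks the more electron-rich trisubstituted alkene and should come from the ring B face anti to the axial C1 carbon (the bulkier C5 sits equatorial on ring B), which sets 9R,10S.

Step 13
Reactants: 19 the ring B epoxide
Product: 20 (4R,6S,9R,10R)-4-bromo-10-chloro-5,5,9-trimethyl-1-methylidenespiro[5.5]undecan-9-ol (route numbering)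
Conditions: LiCl (5 equiv), AcOH (3 equiv), THF, rt → 40 °C
Reagents that add atoms: lithium chloride [Li+].[Cl-]
Why: Buffered halide opening of a trisubstituted epoxide goes by SN2 at the secondary carbon C10 with inversion (Fürst–Plattner trans-diaxial opening of the half-chair with C1 axial) and leaves C9–O untouched, and acetic acid is too weak to ionise C9–O or protonate the C1 methylene.

Step 14
Reactants: 20 the trans chlorohydrin
Product: 21 (4R,6S,9R,10R)-4,9-dibromo-10-chloro-5,5,9-trimethyl-1-methylidenespiro[5.5]undecane (route numbering)
Conditions: Me2C=C(Br)NMe2 (1.5 equiv), CH2Cl2, 0 °C → rt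
Reagents that add atoms: 1-bromo-N,N,2-trimethylprop-1-en-1-amine CC(C)=C(Br)N(C)C
Why: In this neutral deoxybromination with an α-bromoenamine the O-imidoyl group leaves the tertiary centre with help from the trans-vicinal C10 chlorine (chloronium-type participation, as in classical retentive substitutions of vicinal halohydrins) and bromide re-enters at the more substituted carbon C9 on the original face, so C9 stays R and no Brønsted acid is released that could attack the C1 methylene.

Compound list
1 | prenol (3-methylbut-2-en-1-ol) | CC(C)=CCO | starting material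
2 | (2R)-2-bromo-3-chloro-3-methylbutan-1-ol | OC[C@@H](Br)C(C)(C)Cl | intermediate
3 | (2R)-2-bromo-3-chloro-3-methylbutyl trifluoromethanesulfonate | O=S(=O)(OC[C@@H](Br)C(C)(C)Cl)C(F)(F)F | intermediate
4 | ethyl acetoacetate | CCOC(=O)CC(C)=O | starting material
5 | 4-bromo-2-methylbut-1-ene | C=C(C)CCBr | starting material
6 | ethyl 2-acetyl-5-methylhex-5-enoate | CCOC(=O)C(CCC(C)=C)C(C)=O | intermediate
7 | sodium lithium dianion of 6 | [Na+].[Li+].[CH2-]C(=O)[C-](CCC(C)=C)C(=O)OCC | intermediate
8 | ethyl (6R)-6-bromo-7-chloro-7-methyl-2-(3-methylbut-3-en-1-yl)-3-oxooctanoate | CCOC(=O)C(CCC(C)=C)C(=O)CC[C@@H](Br)C(C)(C)Cl | intermediate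
9 | ethyl (2Z,6R)-6-bromo-7-chloro-7-methyl-2-(3-methylbut-3-en-1-yl)-3-(trifluoromethylsulfonyloxy)oct-2-enoate | CCOC(=O)/C(CCC(C)=C)=C(\OS(=O)(=O)C(F)(F)F)CC[C@@H](Br)C(C)(C)Cl | intermediate
10 | (2Z,6R)-6-bromo-7-chloro-1-hydroxy-7-methyl-2-(3-methylbut-3-en-1-yl)oct-2-en-3-yl trifluoromethanesulfonate | OC/C(CCC(C)=C)=C(\OS(=O)(=O)C(F)(F)F)CC[C@@H](Br)C(C)(C)Cl | intermediate
11 | (2Z,6R)-1,6-dibromo-7-chloro-7-methyl-2-(3-methylbut-3-en-1-yl)oct-2-en-3-yl trifluoromethanesulfonate | BrC/C(CCC(C)=C)=C(\OS(=O)(=O)C(F)(F)F)CC[C@@H](Br)C(C)(C)Cl | intermediate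
12 | tributyl(vinyl)stannane | C=C[Sn](CCCC)(CCCC)CCCC | starting material
13 | (4Z,8R)-8-bromo-9-chloro-9-methyl-4-(3-methylbut-3-en-1-yl)deca-1,4-dien-5-yl trifluoromethanesulfonate | C=CC/C(CCC(C)=C)=C(\OS(=O)(=O)C(F)(F)F)CC[C@@H](Br)C(C)(C)Cl | intermediate
14 | (trimethylsilyl)methylmagnesium chloride | C[Si](C)(C)C[Mg]Cl | starting material
15 | [(2Z)-2-[(3R)-3-bromo-4-chloro-4-methylpentyl]-6-methyl-3-(prop-2-en-1-yl)hepta-2,6-dien-1-yl]trimethylsilane | C=C(C)CC/C(CC=C)=C(/C[Si](C)(C)C)CC[C@@H](Br)C(C)(C)Cl | intermediate
16 | C4–C5 bromonium chloride ion pair derived from 15 | C=C(C)CC/C(CC=C)=C(/C[Si](C)(C)C)CC[C@H]1[Br+]C1(C)C.[Cl-] | intermediate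
17 | (4R,6S)-4-bromo-5,5-dimethyl-1-methylidene-6-(3-methylbut-3-en-1-yl)-6-(prop-2-en-1-yl)cyclohexane (route numbering) | C=C1CC[C@@H](Br)C(C)(C)[C@]1(CC=C)CCC(C)=C | intermediate
18 | (4R,6S)-4-bromo-5,5,9-trimethyl-1-methylidenespiro[5.5]undec-9-ene (route numbering) | C=C1CC[C@@H](Br)C(C)(C)[C@]12CCC(C)=CC2 | intermediate
19 | (4R,6S,9R,10S)-4-bromo-9,10-epoxy-5,5,9-trimethyl-1-methylidenespiro[5.5]undecane (route numbering) | C=C1CC[C@@H](Br)C(C)(C)[C@]12CC[C@@]3(C)O[C@H]3C2 | intermediate
20 | (4R,6S,9R,10R)-4-bromo-10-chloro-5,5,9-trimethyl-1-methylidenespiro[5.5]undecan-9-ol (route numbering) | C=C1CC[C@@H](Br)C(C)(C)[C@]12CC[C@@](C)(O)[C@H](Cl)C2 | intermediate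
21 | (4R,6S,9R,10R)-4,9-dibromo-10-chloro-5,5,9-trimethyl-1-methylidenespiro[5.5]undecane (route numbering) | C=C1CC[C@@H](Br)C(C)(C)[C@]12CC[C@@](C)(Br)[C@H](Cl)C2 | target

Total step count: 14. Longest linear sequence: 13 steps (1 to 21 through steps 1, 2 and 4–14). Step 3 is the only side branch.

Steps most likely to fail

Step 10. The silyl group may be lost to a proton before C5–C6 forms. The C1 cation may also be intercepted by the C9 alkene of the axial arm, or part of the material may fold through a boat and erode C6. The fallback reverses the order of the two ring closures; it sets out from 15 and rejoins the route at 18. Ring-closing metathesis of 15 with the second-generation Grubbs catalyst first joins the two arms to [(2Z,5R)-5-bromo-6-chloro-6-methyl-2-(4-methylcyclohex-3-en-1-ylidene)heptyl]trimethylsilane F1. In F1 the competing 1,1-disubstituted alkene no longer exists, and the exocyclic tetrasubstituted alkene keeps its geometry. Solvolysis of F1 in buffered (CF3)2CHOH then spiro-annulates ring A, in the manner of a bisabolene-to-chamigrene cyclisation and with the same chair logic, and gives 18.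

Step 13. The opening may be sluggish or misdirected, because chloride has to reach C10 from the ring B face that carries the axial C1 carbon and its methylene. Ionisation at the tertiary C9 may therefore take over. The fallback makes the tertiary opening productive; it sets out from 19 and rejoins at 21, bypassing 20. Et2AlCl in CH2Cl2 at −78 °C opens 19 at C9 with inversion to give (4R,6S,9S,10S)-4-bromo-9-chloro-5,5,9-trimethyl-1-methylidenespiro[5.5]undecan-10-ol F2. Tf2O and 2,6-lutidine convert it into the C10 trifluoromethanesulfonate of that alcohol F3. On treatment with Bu4NBr the trans chlorine displaces the triflate from the rear, and bromide opens the resulting chloronium ion at the tertiary carbon. This 1,2-chlorine shift inverts C10 once and C9 a second time, which is the configuration of 21.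

Step 14. Three things may go wrong: elimination toward C8 or the methyl group, loss of configuration at C9 if chlorine participation is weak, and capture of the cationic centre by the C1 methylene. The fallback avoids a cation at C9 that must be trapped from outside; it sets out from 18 and rejoins at 21. N-bromosuccinimide and Et4NCl in CH2Cl2 at −78 °C add bromine to the open face of C9=C10 and chloride to the tertiary carbon, giving (4R,6S,9S,10S)-4,10-dibromo-9-chloro-5,5,9-trimethyl-1-methylidenespiro[5.5]undecane F4. Warming F4 in toluene should then trigger the dyotropic 1,2-interchange of the two trans halogens, the rearrangement known from 5,6-dihalo steroids. Each halogen stays on its own face, which leads stereospecifically to 21, to be separated from unchanged F4.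

Further compounds
F1 | step 10 | [(2Z,5R)-5-bromo-6-chloro-6-methyl-2-(4-methylcyclohex-3-en-1-ylidene)heptyl]trimethylsilane | CC1=CC/C(CC1)=C(\C[Si](C)(C)C)CC[C@@H](Br)C(C)(C)Cl
F2 | step 13 | (4R,6S,9S,10S)-4-bromo-9-chloro-5,5,9-trimethyl-1-methylidenespiro[5.5]undecan-10-ol | C=C1CC[C@@H](Br)C(C)(C)[C@]12CC[C@](C)(Cl)[C@@H](O)C2
F3 | step 13 | (4R,6S,9S,10S)-4-bromo-9-chloro-5,5,9-trimethyl-1-methylidenespiro[5.5]undecan-10-yl trifluoromethanesulfonate | C=C1CC[C@@H](Br)C(C)(C)[C@]12CC[C@](C)(Cl)[C@@H](OS(=O)(=O)C(F)(F)F)C2
F4 | step 14 | (4R,6S,9S,10S)-4,10-dibromo-9-chloro-5,5,9-trimethyl-1-methylidenespiro[5.5]undecane | C=C1CC[C@@H](Br)C(C)(C)[C@]12CC[C@](C)(Cl)[C@@H](Br)C2
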